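The readings stem from a simulated flask with constants of no real substance, noise included.

The blue run, which is the very flask asked about, holds 55% of target at 4.00 min, while its intermediate A, averaged over those minutes by trapezoids, stands at 20.7%. Dividing gives 0.665 min⁻¹, which I call the emptying constant: target gained per minute for each unit of intermediate A present, a first-order rate constant read from readings.

- blue: substrate 5 mM; reagent 12.5 mM; the very flask that is asked about, followed so far
- flask: substrate 5.0 mM; reagent 12.5 mM; time 8.0 min

- blue (time / min: intermediate A / %, target / %): 0.333: 13, 1; 0.500: 17, 1; 0.833: 25, 11; 1.33: 27, 17; 2.00: 25, 31; 2.50: 21, 37; 4.00: 18, 55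

(readings scatter by 1.5 percentage points)

- percent here means substrate units held: one side product counts as two
- on the list of suspects stand: substrate <-> intermediate A; reagent + intermediate A <-> intermediate B; intermediate A -> target; reagent + target -> over-reaction product; substrate + intermediate B -> side product

- the moment within 8.0 min at which there is most intermediate A
- the amount of intermediate A, in percent of the substrate charged, at that time
- the first time at which intermediate A reaches 19%, in the same percent, in min

How fast does this flask fill? The first reading, intermediate A plus target, gives 0.420 min⁻¹ of the charge. What does emptying cost on the way to 19%? I take the climb as straight, so its mean is half of the level, emptying takes 0.0632 min⁻¹, less than the fill, and I reckon the crossing at 0.532 min. The top I simply read from the blue run: 27% at 1.33 min, a reading with a scatter of 1.5 percentage points.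

The forecast gives 1.5 min, 27% and 0.6 min, a later crossing than mine, on this ground: "Smoothing the rise".

The flask gives 1.42 min, 27.6% and 0.482 min.

    substrate ⇌ intermediate A (K = 4.77, k = 0.00986 s⁻¹)
    reagent + intermediate A ⇌ intermediate B (K = 31.3 M⁻¹, k = 0.438 M⁻¹ s⁻¹)
    intermediate A → target (k = 0.0118 s⁻¹)
    reagent + target → over-reaction product (k = 0.0854 M⁻¹ s⁻¹)
    substrate + intermediate B → side product (k = 0.604 M⁻¹ s⁻¹)

By 1.42 min the substrate in the flask has fallen to 45.5% while intermediate A stands at its top of 27.6%. From 4.00 min to 8.00 min intermediate A in the flask falls from 16.0% to 4.51%, and the mean of these two ends, 10.3%, gives by the emptying constant an estimated 27.4%, while target plus over-reaction product gains 26 points. In the neighbour with 31 mM of reagent, target plus over-reaction product at 8.00 min stand at 79.2%, which the constant read in the blue run turns into an estimated mean intermediate A of 14.9%, beneath that neighbour's top of 23.2%.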